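Compounds 1–12 are numbered as in the steps and the compound list; 12 is the target. Atom labels: flavanone unit O1, C2, C3, C4, C4a, C5–C8, C8a, with ring B on C2; flavone unit O1'', C2'', C3'', C4'' and so on.

## Analysis of the target

Compound 12 is a biflavonoid in which C3 of a 5,7,4'-trihydroxyflavanone (ring A fused to the dihydropyranone ring C, ring B on C2) is bonded to C3'' of a 5,7,4'-trihydroxyflavone. Its only stereocentres are the adjacent C2 (S) and C3 (R) of ring C; ring B and the flavone are trans, so both can sit equatorial on the half-chair. Both centres are labile: C3–H lies between the C4 carbonyl and the flavone and can enolise, and ring C can open at O1–C2 by a retro-oxa-Michael reaction, which the para-hydroxyl of ring B makes easy under base and which destroys C2. The six phenols add sensitivity to base and oxidants, so they must stay masked to the end and be unmasked without base. The difficulty is twofold: the C3–C3'' bond joins a tertiary sp3 carbon to a fully substituted alkene carbon flanked by an aryl group and a carbonyl, and the absolute configuration must be set in a ring whose thermodynamics fix only the relative one. The strategy rests on ring C: O1, C8a, C4a and C4 form a four-atom heterodiene unit that shares C8a–C4a with ring A, and C2–C3 is a two-carbon unit whose trans substituents, ring B and the flavone, are those of an E-alkene. Ring C is therefore the retron of an oxa-[4+2] cycloaddition between an ortho-quinone methide built on ring A and a 3-styrylflavone, provided C4 is carried one oxidation level below the ketone.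

## Retrosynthetic reasoning

**12 to 11.** The six phenolic O–H bonds of 12 become O–CH3 bonds in 11. Free phenols would not survive palladium catalysis, electrophilic iodine, the acid-released quinone methide or a quinone oxidant, and 12 itself opens at O1–C2 under base. Methyl ethers are inert to all of this and are already present on the commercial building blocks. The price is a final Lewis-acid ether cleavage that must leave C2 and C3 alone.

**11 to 10.** The C4 carbonyl of 11 is traced back to a C4 carbon bearing hydrogen and methoxy in 10. This is a change of oxidation level, not a skeletal cut. It is made because only a carbon at the acetal level can serve as the terminus of the heterodiene. The forward step must remove one hydride from a position benzylic to the trioxygenated ring A and α to oxygen without touching C2–H; it also deletes the uncontrolled C4 centre.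

**10 to 6 and 8 (through 9).** Ring C of 10 is cut at O1–C2 and C3–C4, the two ring C bonds that contain neither a ring A atom nor the C2–C3 bond. This removes the ring and both stereocentres in one move and gives a ring A piece carrying C4 (9, released from 8) and an alkene carrying ring B and the complete flavone (6). Cutting C3–C3'' instead would require a stereocontrolled bond between an enolisable sp3 carbon and a hindered alkene carbon. Cutting only one ring C bond would leave a stereocentre in a labile open-chain precursor. The gain is that the trans relation becomes alkene geometry and the C3–C3'' bond becomes an sp2–sp2 bond. The forward step must be regioselective, transfer the alkene geometry and differentiate the alkene faces.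

**8 to 7.** The acetal carbon of 8 is the formyl carbon of 7; two C–O bonds are cut. The acetal is needed because the aldehyde cannot ionise to a quinone methide that keeps an oxygen on C4.

**6 to 4 and 5.** The bond between C3'' and the styryl carbon is cut. It is an sp2–sp2 bond between a 3-haloflavone and a terminal alkene, made by a palladium coupling that also fixes the E geometry on which the trans relation later depends.

**4 to 3.** The pyranone ring of 4 is cut at O1''–C2'' and at C3''–I. Both bonds form in one electrophilic cyclisation of the ynone 3, and the two equivalent ortho-methoxy groups of 3 remove any regiochemical question.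

**3 to 1 and 2.** The acyl–alkynyl bond is cut, giving two commercial pieces joined by a palladium/copper acylation of the terminal alkyne.

## Alternatives that were turned down

**Alternative 1: asymmetric intramolecular Stetter closure of ring C.**
- Disconnection: only C3–C4 is cut. The precursor is the salicylaldehyde ether A2, in which O1–C2 already exists and C3 is the β-carbon of an alkylidene 1,3-diketone.
- Forward key step: a chiral triazolium-derived carbene turns the aldehyde carbon (future C4) into an acyl anion equivalent that adds to C3 in a 6-exo-trig conjugate addition, giving chromanone A1.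
- For it: C4 arrives as the ketone, so no oxidation step is needed, and carbene-catalysed closures of salicylaldehyde ethers to chroman-4-ones are the best-developed asymmetric Stetter reactions. On both points it is stronger than the chosen route.
- Against it: C2 is not made in the key step. In A2 it is an aryloxy-bearing carbon that is benzylic, allylic and γ to two carbonyls, so under the basic carbene conditions it can lose its proton or its aryloxide. The centre would have to be installed enantioselectively beforehand and then survive. The aldehyde of A2 sits between two ortho oxygen substituents and is deactivated towards carbene addition. A1 is not yet a biflavonoid: the diketone must still be cyclised to the flavone under acid, next to a C3 centre that can undergo retro-Michael opening.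
- Comparison: the chosen strategy arrives with the flavone complete and sets C2 and C3 together from a configurationally inert E-alkene. It pays with one oxidation step.

**Alternative 2: biomimetic Claisen folding of a triketo ester into ring A.**
- Disconnection: C4a–C5 inside ring A. Ring A is built from the open-chain 3,5,7-triketo ester A4, which already carries the flavonyl-substituted enone.
- Forward key step: base generates the carbanion at chain C6, which attacks the ester carbonyl; loss of methoxide and enolisation give the phloroglucinol ring of chalcone A3.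
- For it: it follows the biosynthetic logic, ring A appears with free hydroxyls (either ortho hydroxyl can later close ring C), and C4 is already a ketone. In oxidation-level economy it is equal or better.
- Against it: it spends the key step on the one ring that can be bought (ring A is present in 7). A4 has three acidic methylenes, an ester and a Michael acceptor, so aldol closure of C2 onto the C7 carbonyl, lactonisation to a pyranone and conjugate additions compete with the Claisen mode. After the key step neither stereocentre exists: ring C would still have to be closed from A3 by an enantioselective, reversible oxa-Michael addition of an α-substituted chalcone.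
- Comparison: the chosen strategy uses its key step for ring C and both stereocentres and takes ring A from a commercial aldehyde.

**Alternative 3: anodic quinone methide formation with asymmetric ring C closure.**
- Disconnection: only O1–C2. The precursor is dihydrochalcone A6, with a free phenol on ring B, a free ortho-hydroxyl on ring A and the flavone on the α-carbon.
- Forward key step: anodic two-electron oxidation of the ring B phenol gives para-quinone methide A7; the ortho-hydroxyl of ring A adds to its exocyclic carbon (future C2) under a chiral phosphoric acid to give A5.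
- For it: the C4 ketone is present from the start, and additions of oxygen nucleophiles to para-quinone methides under chiral phosphoric acids are well established. Because C3 of A5 can equilibrate to trans, only C2 needs catalyst control. On these points it is at least as strong as the chosen route, and it uses no stoichiometric oxidant.
- Against it: A6 must already contain the C3–C3'' bond at an enolisable ketone α-carbon, which means an α-arylation with a hindered 3-haloflavone and extra steps. Ring A of A6 and the phenol of A5 are oxidisable in the same potential window. A7 has an acidic hydrogen at C3 and can tautomerise to the hydroxychalcone, after which closure runs through the ordinary reversible chalcone–flavanone manifold with little catalyst control. The supporting electrolyte competes with the chiral phosphate. A5 still needs the same ether cleavage.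
- Comparison: the chosen strategy forms two ring bonds in its key step and makes the congested C3–C3'' link as a simple sp2–sp2 coupling before any stereocentre exists. It gives up the direct ketone for one oxidation step.

Key step: step 5

## Remarks and assumptions

- C4 of 10 forms as a mixture of epimers and is carried as such, since step 6 turns it into the carbonyl carbon.
- C3 has the same spatial arrangement in 10, 11 and 12. Its descriptor is S in 10 and R in 11 and 12 because the C4 carbonyl carbon outranks C2, whereas the C4 carbon bearing hydrogen and methoxy does not.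
- Which hand of the phosphoric acid leads to the (2S) series cannot be predicted with confidence for this pair of reactants. The one that proves to give this series is taken.

## Route

Step 1
Reactants: 1 2,4,6-trimethoxybenzoyl chloride; 2 4-ethynylanisole
Product: 3 3-(4-methoxyphenyl)-1-(2,4,6-trimethoxyphenyl)prop-2-yn-1-one
Conditions: PdCl2(PPh3)2 (2 mol %), CuI (4 mol %), Et3N (1.5 equiv), THF, rt
Reagents that add atoms: none
Why: Acyl Sonogashira coupling: zerovalent palladium formed from PdCl2(PPh3)2 inserts into the C–Cl bond of 1, the copper acetylide of 2 transmetallates and reductive elimination gives the ynone; at room temperature with a tertiary amine the acid chloride should not decarbonylate and the ynone should not be attacked by the base.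

Step 2
Reactants: 3 3-(4-methoxyphenyl)-1-(2,4,6-trimethoxyphenyl)prop-2-yn-1-one
Product: 4 3-iodo-5,7-dimethoxy-2-(4-methoxyphenyl)-4H-chromen-4-one
Conditions: ICl (1.2 equiv), CH2Cl2, −78 °C; then aq. Na2S2O3
Reagents that add atoms: iodine monochloride, ClI
Why: Electrophilic iodocyclisation of an ortho-methoxyaryl ynone: ICl activates the triple bond, an ortho-methoxy oxygen attacks the anisyl-bearing alkyne carbon in the 6-endo-dig mode and chloride removes the methyl group from the oxonium ion. The two ortho-methoxy groups of 3 are equivalent, so only one chromone can form; low temperature and a small excess of ICl are meant to hold back iodination of the electron-rich benzo ring.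

Step 3
Reactants: 4 3-iodo-5,7-dimethoxy-2-(4-methoxyphenyl)-4H-chromen-4-one; 5 4-methoxystyrene
Product: 6 (E)-5,7-dimethoxy-2-(4-methoxyphenyl)-3-[2-(4-methoxyphenyl)ethenyl]-4H-chromen-4-one
Conditions: Pd(OAc)2 (5 mol %), P(o-tol)3 (10 mol %), Et3N (2 equiv), DMF, 90 °C
Reagents that add atoms: none
Why: Mizoroki–Heck reaction: oxidative addition of zerovalent palladium into the C3''–I bond, syn carbopalladation at the terminal alkene carbon of 5 and syn β-hydride elimination give the E-styryl group; 3-haloflavones are established partners in this coupling, and the neutral phosphine/iodide manifold favours attack at the unsubstituted carbon of the electron-rich styrene.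

Step 4
Reactants: 7 2-hydroxy-4,6-dimethoxybenzaldehyde
Product: 8 2-(dimethoxymethyl)-3,5-dimethoxyphenol
Conditions: HC(OMe)3 (5 equiv), MeOH, p-TsOH·H2O (1 mol %), rt; then Et3N; concentrated and used crude
Reagents that add atoms: trimethyl orthoformate, COC(OC)OC; methanol, CO
Why: Acid-catalysed acetalisation driven by the orthoester as dehydrating agent; the excess of methanol keeps the easily ionised acetal from condensing with itself, and the acid is neutralised before concentration so that 8 is not ionised to the quinone methide on isolation.

Step 5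
Reactants: 6 (E)-5,7-dimethoxy-2-(4-methoxyphenyl)-3-[2-(4-methoxyphenyl)ethenyl]-4H-chromen-4-one; 8 2-(dimethoxymethyl)-3,5-dimethoxyphenol
Product: 10 3-[(2S,3S)-4,5,7-trimethoxy-2-(4-methoxyphenyl)chroman-3-yl]-5,7-dimethoxy-2-(4-methoxyphenyl)-4H-chromen-4-one (2,3-trans; both C4 epimers), via methoxy ortho-quinone methide 9 (not isolated)
Conditions: 3,3'-bis(2,4,6-triisopropylphenyl)-1,1'-binaphthyl-2,2'-diyl hydrogen phosphate (10 mol %, enantiomer giving the (2S,3S) product), 5 Å MS, CH2Cl2, −20 °C → rt; 8 (2 equiv) added slowly
Reagents that add atoms: none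
Why: Proposed new method: the phosphoric acid protonates a methoxy group of 8, methanol leaves with help from the ortho-hydroxyl and the two ring methoxy groups, and the resulting oxocarbenium phosphate ion pair, the hydrogen-bonded form of ortho-quinone methide 9, adds as a heterodiene across the styryl double bond of 6, the closest known reaction type being the acid-promoted inverse-demand oxa-[4+2] cycloaddition of alkoxy ortho-quinone methides from salicylaldehyde acetals with styrenes to 4-alkoxy-2-arylchromans, with chiral phosphoric acids known to steer ortho-quinone methide cycloadditions of other alkenes but not of a 1,2-disubstituted styrene such as 6. Ring C closes as a six-membered ring by a concerted, asynchronous, suprafacial [4+2] cycloaddition in which the C3–C4 bond runs ahead of the O1–C2 bond; in the stepwise limit it closes by collapse of the phenol oxygen onto the anisyl-stabilised benzylic cation at C2. The trans relation of C2 and C3 is controlled by the E geometry of the alkene, which the suprafacial addition transfers, and it is also the diequatorial, thermodynamically preferred relation if the addition is stepwise. The absolute configuration of C2 and C3 is controlled by the chiral phosphate, which stays bound to the quinone methide by the O–H···O hydrogen bond and ion pairing. C4 is set by the endo or exo approach, is not controlled and need not be, since step 6 removes it. The step needs regioselectivity (O1 to the anisyl-bearing carbon, C4 to the flavone-bearing carbon), which the para-methoxy group of the styryl ring secures by stabilising positive charge at C2, whereas the competing donor, the ring oxygen of the chromone, is tied up as a vinylogous ester by the C4'' carbonyl. It also needs chemoselectivity over self-condensation of 8 and over arylation of the dimethoxy benzo ring of 6, which slow addition of 8 and low temperature are meant to secure, while the tetrasubstituted, electron-poor C2''=C3'' bond is no competing dienophile. Molecular sieves take up the methanol set free, so that the ionisation is not reversed.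

Step 6
Reactants: 10 3-[(2S,3S)-4,5,7-trimethoxy-2-(4-methoxyphenyl)chroman-3-yl]-5,7-dimethoxy-2-(4-methoxyphenyl)-4H-chromen-4-one
Product: 11 (2S,3R)-3-[5,7-dimethoxy-2-(4-methoxyphenyl)-4-oxo-4H-chromen-3-yl]-5,7-dimethoxy-2-(4-methoxyphenyl)chroman-4-one
Conditions: DDQ (2 equiv), CH2Cl2/H2O (10:1), 0 °C → rt
Reagents that add atoms: water, O
Why: Benzylic oxidation by hydride abstraction: DDQ removes the C4 hydride, which is activated by O1, the 5- and 7-methoxy groups of ring A and the α-methoxy group, water adds to the methyl oxocarbenium ion and the hemiketal loses methanol, as in the DDQ cleavage of electron-rich benzylic ethers. Both C4 epimers converge on 11; C2 is untouched and C3, now α to the ketone, keeps or regains the diequatorial trans arrangement.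

Step 7
Reactants: 11 (2S,3R)-3-[5,7-dimethoxy-2-(4-methoxyphenyl)-4-oxo-4H-chromen-3-yl]-5,7-dimethoxy-2-(4-methoxyphenyl)chroman-4-one
Product: 12 (2S,3R)-3-[5,7-dihydroxy-2-(4-hydroxyphenyl)-4-oxo-4H-chromen-3-yl]-5,7-dihydroxy-2-(4-hydroxyphenyl)chroman-4-one
Conditions: BBr3 (15 equiv), CH2Cl2, −78 °C → rt; then H2O, 0 °C; no basic wash
Reagents that add atoms: none
Why: Lewis-acid cleavage of aryl methyl ethers: BBr3 binds each ether oxygen and bromide attacks the methyl group (SN2), the two methoxy groups peri to the carbonyls going first by chelation; no base is present at any stage, so retro-oxa-Michael opening of ring C is not triggered. Loss of configuration would need both C2 and C3 to invert, and trans is the thermodynamic arrangement.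

## Compound list

1 | 2,4,6-trimethoxybenzoyl chloride | COc1cc(OC)c(C(Cl)=O)c(OC)c1 | starting material
2 | 4-ethynylanisole | C#Cc1ccc(OC)cc1 | starting material
3 | 3-(4-methoxyphenyl)-1-(2,4,6-trimethoxyphenyl)prop-2-yn-1-one | COc1ccc(C#CC(=O)c2c(OC)cc(OC)cc2OC)cc1 | intermediate
4 | 3-iodo-5,7-dimethoxy-2-(4-methoxyphenyl)-4H-chromen-4-one | COc1ccc(-c2oc3cc(OC)cc(OC)c3c(=O)c2I)cc1 | intermediate
5 | 4-methoxystyrene | C=Cc1ccc(OC)cc1 | starting material
6 | (E)-5,7-dimethoxy-2-(4-methoxyphenyl)-3-[2-(4-methoxyphenyl)ethenyl]-4H-chromen-4-one | COc1ccc(/C=C/c2c(-c3ccc(OC)cc3)oc3cc(OC)cc(OC)c3c2=O)cc1 | intermediate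
7 | 2-hydroxy-4,6-dimethoxybenzaldehyde | COc1cc(O)c(C=O)c(OC)c1 | starting material
8 | 2-(dimethoxymethyl)-3,5-dimethoxyphenol | COC(OC)c1c(O)cc(OC)cc1OC | intermediate
9 | 3,5-dimethoxy-6-(methoxymethylidene)cyclohexa-2,4-dien-1-one (ortho-quinone methide, not isolated) | COC=C1C(=O)C=C(OC)C=C1OC | intermediate
10 | 3-[(2S,3S)-4,5,7-trimethoxy-2-(4-methoxyphenyl)chroman-3-yl]-5,7-dimethoxy-2-(4-methoxyphenyl)-4H-chromen-4-one, 2,3-trans, both C4 epimers | COC1c2c(OC)cc(OC)cc2O[C@H](c2ccc(OC)cc2)[C@H]1c1c(-c2ccc(OC)cc2)oc2cc(OC)cc(OC)c2c1=O | intermediate
11 | (2S,3R)-3-[5,7-dimethoxy-2-(4-methoxyphenyl)-4-oxo-4H-chromen-3-yl]-5,7-dimethoxy-2-(4-methoxyphenyl)chroman-4-one | O=C1c2c(OC)cc(OC)cc2O[C@H](c2ccc(OC)cc2)[C@H]1c1c(-c2ccc(OC)cc2)oc2cc(OC)cc(OC)c2c1=O | intermediate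
12 | (2S,3R)-3-[5,7-dihydroxy-2-(4-hydroxyphenyl)-4-oxo-4H-chromen-3-yl]-5,7-dihydroxy-2-(4-hydroxyphenyl)chroman-4-one | O=C1c2c(O)cc(O)cc2O[C@H](c2ccc(O)cc2)[C@H]1c1c(-c2ccc(O)cc2)oc2cc(O)cc(O)c2c1=O | target

## Step count and least certain steps

Total: 7 steps. Longest linear sequence: 6 steps (steps 1, 2, 3, 5, 6, 7); step 4 is a one-step side branch.

**Step 5 (key step, beyond known chemistry).**
- What may go wrong: the alkene of 6 is hindered and only moderately nucleophilic, and the trioxygenated quinone methide is a stabilised, weak electrophile, so self-condensation of 8 can outrun the cycloaddition. Facial discrimination may be poor, because 6 has no hydrogen-bond donor to anchor it to the phosphate. Re-ionisation of the C4 methoxy group of the product, followed by loss of H3, would erase C3.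
- Fallback (sets out from 6 and 8, returns at 11): the cycloaddition is run without asymmetric induction, with Sc(OTf)3 or CF3CO2H in CH2Cl2. This is the known acid-promoted quinone methide–styrene cycloaddition. It should give 10 as a racemate with its mirror image 3-[(2R,3R)-4,5,7-trimethoxy-2-(4-methoxyphenyl)chroman-3-yl]-5,7-dimethoxy-2-(4-methoxyphenyl)-4H-chromen-4-one F1. Oxidation as in step 6 then gives 11 together with (2R,3S)-3-[5,7-dimethoxy-2-(4-methoxyphenyl)-4-oxo-4H-chromen-3-yl]-5,7-dimethoxy-2-(4-methoxyphenyl)chroman-4-one F2. The pair is separated by preparative chromatography on a chiral stationary phase, and the route is rejoined at 11.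

**Step 7.**
- What may go wrong: slow cleavage of the ethers not assisted by a carbonyl forces long exposure to the Lewis acid. Acid-induced opening of ring C at O1–C2, or stepwise inversion of C2 and C3 through the cis isomer, would then erode the enantiomeric purity.
- Fallback (sets out from 6, returns at 12): the methyl ethers are exchanged for benzyl ethers before any stereocentre exists.
  - 6 is demethylated with BBr3 to (E)-5,7-dihydroxy-2-(4-hydroxyphenyl)-3-[2-(4-hydroxyphenyl)ethenyl]-4H-chromen-4-one F3.
  - F3 is benzylated (BnBr, K2CO3, DMF, 70 °C) to (E)-5,7-bis(benzyloxy)-2-[4-(benzyloxy)phenyl]-3-{2-[4-(benzyloxy)phenyl]ethenyl}-4H-chromen-4-one F4.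
  - Purchased 2,4,6-trihydroxybenzaldehyde F5 is benzylated at its two non-chelated hydroxyls (BnBr, 2 equiv, K2CO3, DMF) to 4,6-bis(benzyloxy)-2-hydroxybenzaldehyde F6.
  - F6 is acetalised as in step 4 to 3,5-bis(benzyloxy)-2-(dimethoxymethyl)phenol F7.
  - Cycloaddition of F4 and F7 as in step 5, through 3,5-bis(benzyloxy)-6-(methoxymethylidene)cyclohexa-2,4-dien-1-one F8, gives 3-{(2S,3S)-5,7-bis(benzyloxy)-2-[4-(benzyloxy)phenyl]-4-methoxychroman-3-yl}-5,7-bis(benzyloxy)-2-[4-(benzyloxy)phenyl]-4H-chromen-4-one F9.
  - DDQ as in step 6 gives (2S,3R)-5,7-bis(benzyloxy)-2-[4-(benzyloxy)phenyl]-3-{5,7-bis(benzyloxy)-2-[4-(benzyloxy)phenyl]-4-oxo-4H-chromen-3-yl}chroman-4-one F10.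
  - Hydrogenolysis (H2, Pd(OH)2/C, THF/MeOH, rt) gives 12 without any Lewis acid.

**Step 6.**
- What may go wrong: hydride abstraction may be slow from the epimer whose C4–H lies near the plane of ring A (methoxy pseudo-axial to avoid the 5-methoxy group). Abstraction of the C2 hydrogen, a para-methoxybenzylic ether hydrogen, may compete.
- Fallback (sets out from 10, returns at 11): the C4 methoxy group is exchanged for hydroxyl by SN1 hydrolysis (dilute HCl, THF/H2O, 0 °C), which works for both epimers. This gives 3-[(2S,3S)-4-hydroxy-5,7-dimethoxy-2-(4-methoxyphenyl)chroman-3-yl]-5,7-dimethoxy-2-(4-methoxyphenyl)-4H-chromen-4-one F11. The benzylic alcohol is oxidised with Dess–Martin periodinane (NaHCO3, CH2Cl2) to 11.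

**Step 2.**
- What may go wrong: iodination of the benzo ring at the positions flanked by methoxy groups may compete with activation of the alkyne and lead to over-iodinated chromones.
- Fallback (sets out from 3, returns at 4): electrophilic iodine is avoided.
  - BCl3 (CH2Cl2, −78 → 0 °C) cleaves one methoxy group ortho to the carbonyl by chelation, giving 1-(2-hydroxy-4,6-dimethoxyphenyl)-3-(4-methoxyphenyl)prop-2-yn-1-one F12.
  - Et2NH in EtOH at reflux closes the six-membered ring through the enaminone, giving 5,7-dimethoxy-2-(4-methoxyphenyl)-4H-chromen-4-one F13.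
  - Lithiation at C3 with lithium diisopropylamide (THF, −78 °C) and quenching with I2 gives 4.

## Further compounds

F1 | step 5 | 3-[(2R,3R)-4,5,7-trimethoxy-2-(4-methoxyphenyl)chroman-3-yl]-5,7-dimethoxy-2-(4-methoxyphenyl)-4H-chromen-4-one (mirror image of 10, C4 epimers) | COC1c2c(OC)cc(OC)cc2O[C@@H](c2ccc(OC)cc2)[C@@H]1c1c(-c2ccc(OC)cc2)oc2cc(OC)cc(OC)c2c1=O
F2 | step 5 | (2R,3S)-3-[5,7-dimethoxy-2-(4-methoxyphenyl)-4-oxo-4H-chromen-3-yl]-5,7-dimethoxy-2-(4-methoxyphenyl)chroman-4-one (mirror image of 11) | O=C1c2c(OC)cc(OC)cc2O[C@@H](c2ccc(OC)cc2)[C@@H]1c1c(-c2ccc(OC)cc2)oc2cc(OC)cc(OC)c2c1=O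
F3 | step 7 | (E)-5,7-dihydroxy-2-(4-hydroxyphenyl)-3-[2-(4-hydroxyphenyl)ethenyl]-4H-chromen-4-one | Oc1ccc(/C=C/c2c(-c3ccc(O)cc3)oc3cc(O)cc(O)c3c2=O)cc1
F4 | step 7 | (E)-5,7-bis(benzyloxy)-2-[4-(benzyloxy)phenyl]-3-{2-[4-(benzyloxy)phenyl]ethenyl}-4H-chromen-4-one | O=c1c(/C=C/c2ccc(OCc3ccccc3)cc2)c(-c2ccc(OCc3ccccc3)cc2)oc2cc(OCc3ccccc3)cc(OCc3ccccc3)c12
F5 | step 7 | 2,4,6-trihydroxybenzaldehyde | O=Cc1c(O)cc(O)cc1O
F6 | step 7 | 4,6-bis(benzyloxy)-2-hydroxybenzaldehyde | O=Cc1c(O)cc(OCc2ccccc2)cc1OCc1ccccc1
F7 | step 7 | 3,5-bis(benzyloxy)-2-(dimethoxymethyl)phenol | COC(OC)c1c(O)cc(OCc2ccccc2)cc1OCc1ccccc1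
F8 | step 7 | 3,5-bis(benzyloxy)-6-(methoxymethylidene)cyclohexa-2,4-dien-1-one | COC=C1C(=O)C=C(OCc2ccccc2)C=C1OCc1ccccc1
F9 | step 7 | 3-{(2S,3S)-5,7-bis(benzyloxy)-2-[4-(benzyloxy)phenyl]-4-methoxychroman-3-yl}-5,7-bis(benzyloxy)-2-[4-(benzyloxy)phenyl]-4H-chromen-4-one (C4 epimers) | COC1c2c(OCc3ccccc3)cc(OCc3ccccc3)cc2O[C@H](c2ccc(OCc3ccccc3)cc2)[C@H]1c1c(-c2ccc(OCc3ccccc3)cc2)oc2cc(OCc3ccccc3)cc(OCc3ccccc3)c2c1=O
F10 | step 7 | (2S,3R)-5,7-bis(benzyloxy)-2-[4-(benzyloxy)phenyl]-3-{5,7-bis(benzyloxy)-2-[4-(benzyloxy)phenyl]-4-oxo-4H-chromen-3-yl}chroman-4-one | O=C1c2c(OCc3ccccc3)cc(OCc3ccccc3)cc2O[C@H](c2ccc(OCc3ccccc3)cc2)[C@H]1c1c(-c2ccc(OCc3ccccc3)cc2)oc2cc(OCc3ccccc3)cc(OCc3ccccc3)c2c1=O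
F11 | step 6 | 3-[(2S,3S)-4-hydroxy-5,7-dimethoxy-2-(4-methoxyphenyl)chroman-3-yl]-5,7-dimethoxy-2-(4-methoxyphenyl)-4H-chromen-4-one (C4 epimers) | OC1c2c(OC)cc(OC)cc2O[C@H](c2ccc(OC)cc2)[C@H]1c1c(-c2ccc(OC)cc2)oc2cc(OC)cc(OC)c2c1=O
F12 | step 2 | 1-(2-hydroxy-4,6-dimethoxyphenyl)-3-(4-methoxyphenyl)prop-2-yn-1-one | COc1ccc(C#CC(=O)c2c(O)cc(OC)cc2OC)cc1
F13 | step 2 | 5,7-dimethoxy-2-(4-methoxyphenyl)-4H-chromen-4-one | COc1ccc(-c2cc(=O)c3c(OC)cc(OC)cc3o2)cc1
A1 | alternative 1 | (2S,3R)-5,7-dimethoxy-2-(4-methoxyphenyl)-3-{1-(4-methoxyphenyl)-3-[2-(methoxymethoxy)-4,6-dimethoxyphenyl]-1,3-dioxopropan-2-yl}chroman-4-one | O=C1c2c(OC)cc(OC)cc2O[C@H](c2ccc(OC)cc2)[C@H]1C(C(=O)c1ccc(OC)cc1)C(=O)c1c(OCOC)cc(OC)cc1OC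
A2 | alternative 1 | 2-{[(1S)-3-(4-methoxybenzoyl)-1-(4-methoxyphenyl)-4-[2-(methoxymethoxy)-4,6-dimethoxyphenyl]-4-oxobut-2-en-1-yl]oxy}-4,6-dimethoxybenzaldehyde | O=Cc1c(OC)cc(OC)cc1O[C@H](c1ccc(OC)cc1)C=C(C(=O)c1ccc(OC)cc1)C(=O)c1c(OCOC)cc(OC)cc1OC
A3 | alternative 2 | (E)-2-[5,7-dimethoxy-2-(4-methoxyphenyl)-4-oxo-4H-chromen-3-yl]-3-(4-methoxyphenyl)-1-(2,4,6-trihydroxyphenyl)prop-2-en-1-one | Oc1cc(O)c(C(=O)/C(=C/c2ccc(OC)cc2)c2c(-c3ccc(OC)cc3)oc3cc(OC)cc(OC)c3c2=O)c(O)c1
A4 | alternative 2 | methyl (E)-8-[5,7-dimethoxy-2-(4-methoxyphenyl)-4-oxo-4H-chromen-3-yl]-9-(4-methoxyphenyl)-3,5,7-trioxonon-8-enoate | COC(=O)CC(=O)CC(=O)CC(=O)/C(=C/c1ccc(OC)cc1)c1c(-c2ccc(OC)cc2)oc2cc(OC)cc(OC)c2c1=O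
A5 | alternative 3 | (2S,3R)-2-(4-hydroxyphenyl)-5,7-dimethoxy-3-[5,7-dimethoxy-2-(4-methoxyphenyl)-4-oxo-4H-chromen-3-yl]chroman-4-one | O=C1c2c(OC)cc(OC)cc2O[C@H](c2ccc(O)cc2)[C@H]1c1c(-c2ccc(OC)cc2)oc2cc(OC)cc(OC)c2c1=O
A6 | alternative 3 | 1-(2-hydroxy-4,6-dimethoxyphenyl)-2-[5,7-dimethoxy-2-(4-methoxyphenyl)-4-oxo-4H-chromen-3-yl]-3-(4-hydroxyphenyl)propan-1-one (α-carbon configurationally labile, no descriptor) | O=C(c1c(O)cc(OC)cc1OC)C(Cc1ccc(O)cc1)c1c(-c2ccc(OC)cc2)oc2cc(OC)cc(OC)c2c1=O
A7 | alternative 3 | 4-{3-(2-hydroxy-4,6-dimethoxyphenyl)-2-[5,7-dimethoxy-2-(4-methoxyphenyl)-4-oxo-4H-chromen-3-yl]-3-oxopropylidene}cyclohexa-2,5-dien-1-one | O=C1C=CC(=CC(C(=O)c2c(O)cc(OC)cc2OC)c2c(-c3ccc(OC)cc3)oc3cc(OC)cc(OC)c3c2=O)C=C1
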